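**Plan**

- Numbering: 3,7-dioxabicyclo[3.3.0]octane core with bridgeheads C1/C5, aryl carbons C2 (3-hydroxy-4,5-dimethoxyphenyl) and C6 (3,4,5-trimethoxyphenyl), methylenes C4/C8. The target is (1R,2S,5R,6S), both aryl groups exo.
- Retrosynthesis: cut the two benzylic ether bonds C2–O3 and C6–O7 (both tetrahydrofuran rings open to a tetraol), then the C–C bonds C1–C2 and C5–C6.
- Enabling feature: the chain C8–C1–C5–C4 shared by the two rings is a γ-alkoxybutenolide in disguise (C8 = lactone carbonyl, C4 = acetal carbon). Its β-carbon C5 accepts the acyl-anion carbon C6, and its α-carbon C1, as the enolate, accepts the aldehyde carbon C2.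
- Forward: butenolide, aryl dithiane and aryl aldehyde are joined in one pot (C5–C6, then C1–C2). Dithiane hydrolysis and LiAlH4 give the tetraol, both rings close in one acid step, and the phenol is released last.
- Stereochemistry: (−)-menthol fixes the (5R) acetal by crystallisation. The acetal directs C5, the new C5 substituent directs C1 (trans), and C2/C6 are set exo when the benzylic cations are captured.

Key step: step 5

Remark: the benzylic carbinol carbons created in steps 5 and 7 are expected as epimer mixtures and are written without configuration in 13–15; both are ionised in step 8, so no control is sought there.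

**Route**

Step 1
Reactants: 1 furfural
Product: 3 5-hydroxyfuran-2(5H)-one (racemic), via furfural endoperoxide 2 (not isolated)
Conditions: O2, 3,7-bis(dimethylamino)phenothiazin-5-ium chloride (methylene blue, cat.), MeOH, hν (visible), 20 °C
Reagents that add atoms: oxygen, O=O
Why: Dye-sensitised photooxygenation, in which singlet oxygen adds across C2/C5 of the furan in a [4+2] cycloaddition and methanol solvolyses the endoperoxide with loss of the formyl carbon as methyl formate, leaving the γ-hydroxybutenolide, whose hemiacetal configuration is irrelevant because it epimerises freely.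

Step 2
Reactants: 3 5-hydroxyfuran-2(5H)-one; 4 (1R,2S,5R)-menthol
Product: 6 (5R)-5-[(1R,2S,5R)-menthyloxy]furan-2(5H)-one, via (5S)-acetal epimer 5 (not isolated)
Conditions: TsOH·H2O (cat.), toluene, reflux with azeotropic removal of water; crystallisation from petroleum ether at −20 °C, mother liquor re-equilibrated with TsOH·H2O
Reagents that add atoms: none
Why: Acid-catalysed acetalisation of the pseudo-acid hemiacetal with the secondary alcohol; both C5 epimers form and interconvert under the acid, and because the (5R) epimer is the one that crystallises, re-equilibration funnels the material into it (crystallisation-driven epimerisation), the menthol stereocentres being the source of chirality.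

Step 3
Reactants: 7 3,4,5-trimethoxybenzaldehyde
Product: 8 2-(3,4,5-trimethoxyphenyl)-1,3-dithiane
Conditions: HS(CH2)3SH, BF3·OEt2 (cat.), CH2Cl2, 0 °C → rt
Reagents that add atoms: propane-1,3-dithiol, SCCCS
Why: Lewis-acid-catalysed dithioacetalisation of an aromatic aldehyde, which turns the carbonyl carbon (the future C6) into an acidic position for umpolung.

Step 4
Reactants: 9 3-hydroxy-4,5-dimethoxybenzaldehyde
Product: 10 3,4-dimethoxy-5-(triisopropylsilyloxy)benzaldehyde
Conditions: i-Pr3SiCl, imidazole, DMF, rt
Reagents that add atoms: chlorotriisopropylsilane, CC(C)[Si](Cl)(C(C)C)C(C)C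
Why: Standard phenol silylation (silyl chloride and imidazole); the bulky silyl ether removes the acidic proton that would quench the enolate in step 5 and is expected to survive organolithium, hydride and Lewis acid conditions.

Step 5
Reactants: 8 2-(3,4,5-trimethoxyphenyl)-1,3-dithiane; 6 (5R)-5-[(1R,2S,5R)-menthyloxy]furan-2(5H)-one; 10 3,4-dimethoxy-5-(triisopropylsilyloxy)benzaldehyde
Product: 13 (3S,4R,5R)-3-{[3,4-dimethoxy-5-(triisopropylsilyloxy)phenyl](hydroxy)methyl}-5-[(1R,2S,5R)-menthyloxy]-4-[2-(3,4,5-trimethoxyphenyl)-1,3-dithian-2-yl]dihydrofuran-2(3H)-one (carbinol epimers), via 2-lithio-2-(3,4,5-trimethoxyphenyl)-1,3-dithiane 11 (not isolated), via lithium lactone enolate 12 (not isolated)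
Conditions: n-BuLi, THF, −78 → −30 °C; then 6, −78 °C; then 10, −78 °C; AcOH, −78 °C
Reagents that add atoms: none
Why: n-BuLi removes the proton between the two sulfur atoms of 8, and the sulfur-stabilised benzylic anion 11, an acyl anion equivalent for C6, adds to the β-carbon of 6 (C5–C6 bond); the lithium enolate 12 so formed adds through its α-carbon to aldehyde 10 (C1–C2 bond) before a cold acetic acid quench. The closest known reaction type is the tandem conjugate addition–aldol (Michael–aldol) reaction of lithiated 2-aryl-1,3-dithianes with γ-alkoxybutenolides and aromatic aldehydes. No ring is closed; the step joins the three fragments into the complete carbon skeleton. C5 (lactone C4) is controlled by the (5R) acetal, whose menthyloxy group blocks one face so that the nucleophile enters trans to it; C1 (lactone C3) is controlled by the new dithianyl group, the aldehyde being taken up trans to it; the carbinol carbon C2 forms without control, which is harmless because that centre is ionised in step 8. The step needs 1,4- rather than 1,2-addition, secured by the soft, delocalised and hindered aryl dithiane anion and the unhindered β-carbon of the butenolide, and it needs an aldolate that does not revert, secured by trapping and protonating at −78 °C.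

Step 6
Reactants: 13 aldol adduct
Product: 14 (3S,4R,5R)-3-{[3,4-dimethoxy-5-(triisopropylsilyloxy)phenyl](hydroxy)methyl}-5-[(1R,2S,5R)-menthyloxy]-4-(3,4,5-trimethoxybenzoyl)dihydrofuran-2(3H)-one (carbinol epimers)
Conditions: Hg(ClO4)2·3H2O, CaCO3, THF/H2O (5:1), 0 °C → rt
Reagents that add atoms: water, O
Why: Thiophilic metal-assisted dithioacetal hydrolysis, in which the mercury salt binds both sulfur atoms and water delivers the ketone oxygen while CaCO3 keeps the medium near neutral so that the benzylic carbinol, menthyl acetal, lactone and silyl ether are left alone; C5, now α to the ketone, already sits in the more stable all-trans arrangement.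

Step 7
Reactants: 14 keto lactone
Product: 15 (2R,3R)-2-{[3,4-dimethoxy-5-(triisopropylsilyloxy)phenyl](hydroxy)methyl}-3-[hydroxy(3,4,5-trimethoxyphenyl)methyl]butane-1,4-diol (carbinol epimers)
Conditions: LiAlH4, THF, 0 °C → rt; then H2O, aq. NaOH
Reagents that add atoms: none
Why: Exhaustive hydride reduction, in which LiAlH4 takes the aryl ketone to the C6 carbinol (new centre, uncontrolled and erased in step 8), the lactone carbonyl to the C8 alcohol and, once the opened lactone has expelled menthoxide, the acetal carbon to the C4 alcohol; C1 and C5 are untouched because carbonyl addition is faster than enolisation at 0 °C.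

Step 8
Reactants: 15 tetraol
Product: 17 (1R,2S,5R,6S)-2-[3,4-dimethoxy-5-(triisopropylsilyloxy)phenyl]-6-(3,4,5-trimethoxyphenyl)-3,7-dioxabicyclo[3.3.0]octane, via monocyclic tetrahydrofuran diol 16 (not isolated)
Conditions: BF3·OEt2, CH2Cl2, −20 → 0 °C, short reaction time; Et3N quench
Reagents that add atoms: none
Why: Twofold acid-promoted SN1 cycloetherification, in which each electron-rich benzylic carbinol ionises whatever its configuration and the planar cation is captured in a five-membered closure by the primary hydroxyl of the neighbouring branch (C4–OH onto C2, C8–OH onto C6), allylic strain keeping the C1–H or C5–H bond in the aryl plane so that the oxygen arrives on the face that leaves the aryl group trans to the adjacent ring carbon, that is exo on the cis-fused bicycle dictated by the (1R,5R) backbone, which sets C2 and C6 as S under kinetic control before the acid is quenched.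

Step 9
Reactants: 17 silyl-protected furofuran
Product: 18 5-[(1R,2S,5R,6S)-6-(3,4,5-trimethoxyphenyl)-3,7-dioxabicyclo[3.3.0]octan-2-yl]-2,3-dimethoxyphenol (CNP0181235.1)
Conditions: Bu4NF, AcOH, THF, 0 °C → rt
Reagents that add atoms: none
Why: Fluoride-induced cleavage of the aryl silyl ether, driven by Si–F bond formation and buffered by acetic acid; the aryl methyl ethers and the two cyclic benzylic ethers do not respond to fluoride, so the four stereocentres are untouched.

**Compound list**

1 | furfural | O=Cc1ccco1 | starting material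
2 | furfural endoperoxide (2,3,7-trioxabicyclo[2.2.1]hept-5-ene-1-carbaldehyde) | O=CC12C=CC(OO1)O2 | intermediate (not isolated)
3 | 5-hydroxyfuran-2(5H)-one (racemic) | OC1C=CC(=O)O1 | intermediate
4 | (1R,2S,5R)-menthol | CC(C)[C@@H]1CC[C@@H](C)C[C@H]1O | starting material
5 | (5S)-5-[(1R,2S,5R)-menthyloxy]furan-2(5H)-one, the acetal epimer of 6 | CC(C)[C@@H]1CC[C@@H](C)C[C@H]1O[C@@H]2C=CC(=O)O2 | intermediate (not isolated)
6 | (5R)-5-[(1R,2S,5R)-menthyloxy]furan-2(5H)-one | CC(C)[C@@H]1CC[C@@H](C)C[C@H]1O[C@H]2C=CC(=O)O2 | intermediate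
7 | 3,4,5-trimethoxybenzaldehyde | COc1cc(C=O)cc(OC)c1OC | starting material
8 | 2-(3,4,5-trimethoxyphenyl)-1,3-dithiane | COc1cc(C2SCCCS2)cc(OC)c1OC | intermediate
9 | 3-hydroxy-4,5-dimethoxybenzaldehyde | COc1cc(C=O)cc(O)c1OC | starting material
10 | 3,4-dimethoxy-5-(triisopropylsilyloxy)benzaldehyde | COc1cc(C=O)cc(O[Si](C(C)C)(C(C)C)C(C)C)c1OC | intermediate
11 | 2-lithio-2-(3,4,5-trimethoxyphenyl)-1,3-dithiane | [Li]C1(c2cc(OC)c(OC)c(OC)c2)SCCCS1 | intermediate (not isolated)
12 | lithium enolate of (4R,5R)-5-menthyloxy-4-[2-(3,4,5-trimethoxyphenyl)-1,3-dithian-2-yl]dihydrofuran-2(3H)-one | CC(C)[C@@H]1CC[C@@H](C)C[C@H]1O[C@H]2[C@H](C3(c4cc(OC)c(OC)c(OC)c4)SCCCS3)C=C(O[Li])O2 | intermediate (not isolated)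
13 | (3S,4R,5R)-3-{[3,4-dimethoxy-5-(triisopropylsilyloxy)phenyl](hydroxy)methyl}-5-[(1R,2S,5R)-menthyloxy]-4-[2-(3,4,5-trimethoxyphenyl)-1,3-dithian-2-yl]dihydrofuran-2(3H)-one, all-trans on the lactone, carbinol carbon as epimers | CC(C)[C@@H]1CC[C@@H](C)C[C@H]1O[C@H]2[C@H](C3(c4cc(OC)c(OC)c(OC)c4)SCCCS3)[C@@H](C(O)c3cc(O[Si](C(C)C)(C(C)C)C(C)C)c(OC)c(OC)c3)C(=O)O2 | intermediate
14 | (3S,4R,5R)-3-{[3,4-dimethoxy-5-(triisopropylsilyloxy)phenyl](hydroxy)methyl}-5-[(1R,2S,5R)-menthyloxy]-4-(3,4,5-trimethoxybenzoyl)dihydrofuran-2(3H)-one, carbinol carbon as epimers | CC(C)[C@@H]1CC[C@@H](C)C[C@H]1O[C@H]2[C@H](C(=O)c3cc(OC)c(OC)c(OC)c3)[C@@H](C(O)c3cc(O[Si](C(C)C)(C(C)C)C(C)C)c(OC)c(OC)c3)C(=O)O2 | intermediate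
15 | (2R,3R)-2-{[3,4-dimethoxy-5-(triisopropylsilyloxy)phenyl](hydroxy)methyl}-3-[hydroxy(3,4,5-trimethoxyphenyl)methyl]butane-1,4-diol, both carbinol carbons as epimers | COc1cc(C(O)[C@@H](CO)[C@H](CO)C(O)c2cc(OC)c(OC)c(OC)c2)cc(O[Si](C(C)C)(C(C)C)C(C)C)c1OC | intermediate
16 | [(2S,3R,4R)-4-{[3,4-dimethoxy-5-(triisopropylsilyloxy)phenyl](hydroxy)methyl}-2-(3,4,5-trimethoxyphenyl)oxolan-3-yl]methanol, the monocycle with the O7 ring closed | COc1cc(C(O)[C@H]2CO[C@H](c3cc(OC)c(OC)c(OC)c3)[C@H]2CO)cc(O[Si](C(C)C)(C(C)C)C(C)C)c1OC | intermediate (not isolated)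
17 | (1R,2S,5R,6S)-2-[3,4-dimethoxy-5-(triisopropylsilyloxy)phenyl]-6-(3,4,5-trimethoxyphenyl)-3,7-dioxabicyclo[3.3.0]octane | COc1cc([C@H]2OC[C@H]3[C@@H]2CO[C@@H]3c2cc(OC)c(OC)c(OC)c2)cc(O[Si](C(C)C)(C(C)C)C(C)C)c1OC | intermediate
18 | 5-[(1R,2S,5R,6S)-6-(3,4,5-trimethoxyphenyl)-3,7-dioxabicyclo[3.3.0]octan-2-yl]-2,3-dimethoxyphenol (CNP0181235.1) | COc1cc([C@H]2OC[C@H]3[C@@H]2CO[C@@H]3c2cc(OC)c(OC)c(OC)c2)cc(O)c1OC | target

**Step count**

Total: 9 steps. Longest linear sequence: 7 steps (1, 2, 5, 6, 7, 8, 9, from furfural).

**Steps most likely to fail**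

Step 8. What may go wrong: capture of the benzylic cations with too little exo preference, capture by the other benzylic hydroxyl instead of the primary one (a 2,5-diaryltetrahydrofuran), or epimerisation of the benzylic ether carbons by the acid after closure. The fallback takes ring formation away from the cation. Tetraol 15 would be treated with MeSO2Cl (about two equivalents) in pyridine at 0 °C, which sulfonylates the two primary hydroxyls first. In the resulting bis-mesylate F1 (not isolated) each benzylic hydroxyl displaces the mesylate on the neighbouring branch by SN2 at the primary carbons C4 and C8, so the ether bonds O3–C4 and O7–C8 are formed instead of O3–C2 and O7–C6. Because the carbinol configurations are carried over, the furofuran would be obtained as the mixture of C2/C6 epimers F2. F2 would then be equilibrated at the benzylic carbons with TsOH·H2O in CH2Cl2, the exo,exo isomer 17 separated by chromatography and the endo epimers returned to the acid. This equilibrium is not expected to be one-sided, so the recycling is part of the fallback. The route is rejoined at 17.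

Step 5. What may go wrong: incomplete trapping of enolate 12 through proton transfer, reversal of the aldol addition on warming or, less likely, 1,2-addition of 11 to the lactone carbonyl. The fallback makes the two C–C bonds in separate operations with a different enolate equivalent. Dithiane 8 would be lithiated and added to 6 as before, but the enolate protonated to give the Michael adduct F3. F3 would be converted with LiN(i-Pr)2 and Me3SiCl (THF, −78 °C) into the silyl ketene acetal F4. A Mukaiyama aldol reaction of F4 with aldehyde 10 (BF3·OEt2, CH2Cl2, −78 °C), which does not revert under these conditions and should again take place trans to the dithianyl group, would give 13 after aqueous work-up, where the route is rejoined.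

Step 6. What may go wrong: once the ketone is unmasked, the keto lactone can lose the aldol hydroxyl by dehydration or retro-aldol cleavage, or undergo β-elimination of the acetal oxygens next to the new ketone; the hydrolysis may also stall on the hindered quaternary dithiane. The fallback reverses the order of unmasking and reduction. Adduct 13 would be reduced with LiAlH4 (THF, 0 °C → rt) while the dithiane is still in place, giving the dithianyl triol F5 and menthol. F5, which has neither a carbonyl group nor an acetal, would be hydrolysed by S-alkylation (MeI, CaCO3, MeCN/H2O, 40 °C) to the hydroxy ketone F6, expected to sit in equilibrium with its five-membered hemiketal. NaBH4 in MeOH would reduce F6 to tetraol 15, where the route is rejoined.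

**Further compounds**

F1 | step 8 | bis(methanesulfonate) of the two primary hydroxyls of tetraol 15, (2R,3R) backbone, carbinol carbons as epimers | COc1cc(C(O)[C@@H](COS(C)(=O)=O)[C@H](COS(C)(=O)=O)C(O)c2cc(OC)c(OC)c(OC)c2)cc(O[Si](C(C)C)(C(C)C)C(C)C)c1OC
F2 | step 8 | (1R,5R)-2-[3,4-dimethoxy-5-(triisopropylsilyloxy)phenyl]-6-(3,4,5-trimethoxyphenyl)-3,7-dioxabicyclo[3.3.0]octane as the mixture of epimers at C2 and C6 | COc1cc(C2OC[C@H]3[C@@H]2COC3c2cc(OC)c(OC)c(OC)c2)cc(O[Si](C(C)C)(C(C)C)C(C)C)c1OC
F3 | step 5 | (4R,5R)-5-[(1R,2S,5R)-menthyloxy]-4-[2-(3,4,5-trimethoxyphenyl)-1,3-dithian-2-yl]dihydrofuran-2(3H)-one | CC(C)[C@@H]1CC[C@@H](C)C[C@H]1O[C@H]2[C@H](C3(c4cc(OC)c(OC)c(OC)c4)SCCCS3)CC(=O)O2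
F4 | step 5 | trimethylsilyl ketene acetal of F3 (2-trimethylsilyloxy-4,5-dihydrofuran) | CC(C)[C@@H]1CC[C@@H](C)C[C@H]1O[C@H]2[C@H](C3(c4cc(OC)c(OC)c(OC)c4)SCCCS3)C=C(O[Si](C)(C)C)O2
F5 | step 6 | (2R,3R)-2-{[3,4-dimethoxy-5-(triisopropylsilyloxy)phenyl](hydroxy)methyl}-3-[2-(3,4,5-trimethoxyphenyl)-1,3-dithian-2-yl]butane-1,4-diol, carbinol carbon as epimers | COc1cc(C(O)[C@@H](CO)[C@H](CO)C2(c3cc(OC)c(OC)c(OC)c3)SCCCS2)cc(O[Si](C(C)C)(C(C)C)C(C)C)c1OC
F6 | step 6 | hydroxy ketone from F5 (open form): the 3,4,5-trimethoxybenzoyl analogue of tetraol 15 | COc1cc(C(O)[C@@H](CO)[C@H](CO)C(=O)c2cc(OC)c(OC)c(OC)c2)cc(O[Si](C(C)C)(C(C)C)C(C)C)c1OC
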